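**Strategy**

In each end ring, C3 and C4 carry a (3S,4S) threo diol and sit between the C2 methylene and the methyl-substituted alkene carbon C5. This C2–C5 unit is L-tartrate with its two carboxyl carbons at different oxidation levels. The route rests on closing the C5=C6 bond of the six-membered ring by an amine-catalysed aldol condensation of an acyclic 7-oxo aldehyde (C7 aldehyde, C5 methyl ketone, diol as acetonide). One operation gives the ring, its tetrasubstituted alkene and the C7 formyl handle. The enal supplies ring A (alkyne, Sonogashira) and ring B (hydroboration, Suzuki); two E-selective Wittig reactions with the C10 dialdehyde complete the chain.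

Key step: step 9

Remarks on the chemistry:
- Carotenoid numbering is used (ring C1–C6, chain from C7, primes for the ring B half).
- Counted from the aldehyde carbon C7, the ketone carbon C5 is the seventh chain atom, so the cyclisation substrate 13 is a 7-oxo aldehyde (1,7-dicarbonyl compound).
- Compounds 9 and 11 are carried as mixtures at the carbinol carbon, and 11 and 12 as E/Z enol ether mixtures; these elements disappear in steps 7 and 8.
- The acetonides are removed at the phosphonium salt stage, because acid treatment of the finished polyene would ionise the allylic C4–O bonds.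
- Compounds 1, 4, 6, 10, 15, 17 and 30 are commercial. All polyene work is done under argon in the dark.

**Route**

Step 1
Reactants: 1 diethyl 2,3-O-isopropylidene-L-tartrate
Product: 2 ethyl (4R,5S)-5-(hydroxymethyl)-2,2-dimethyl-1,3-dioxolane-4-carboxylate
Conditions: NaBH4 (0.6 equiv), EtOH, 0 °C to rt
Reagents that add atoms: none
Why: Partial borohydride reduction of one of two homotopic, α-alkoxy-activated ester groups; a deficit of hydride should favour the hydroxy ester, unreacted 1 and the over-reduced diol are separable, and no stereocentre is touched.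

Step 2
Reactants: 2 ethyl (4R,5S)-5-(hydroxymethyl)-2,2-dimethyl-1,3-dioxolane-4-carboxylate
Product: 3 ethyl (4R,5S)-2,2-dimethyl-5-{[(trifluoromethanesulfonyl)oxy]methyl}-1,3-dioxolane-4-carboxylate
Conditions: Tf2O, pyridine, CH2Cl2, −30 °C
Reagents that add atoms: trifluoromethanesulfonic anhydride, O=S(=O)(OS(=O)(=O)C(F)(F)F)C(F)(F)F
Why: O-Sulfonylation of the primary alcohol; a triflate is chosen because substitution at a carbon β to the dioxolane oxygen is slow with weaker leaving groups.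

Step 3
Reactants: 3 ethyl (4R,5S)-2,2-dimethyl-5-{[(trifluoromethanesulfonyl)oxy]methyl}-1,3-dioxolane-4-carboxylate; 4 isobutyronitrile
Product: 5 ethyl (4R,5S)-5-(2-cyano-2-methylpropyl)-2,2-dimethyl-1,3-dioxolane-4-carboxylate
Conditions: 4, LDA, THF, −78 °C; then 3, −78 °C; AcOH quench at −78 °C
Reagents that add atoms: none
Why: SN2 alkylation of a lithiated nitrile; the slim, strongly nucleophilic α-cyano carbanion should displace the primary triflate at −78 °C faster than it adds to or deprotonates the ester, forming the C1–C2 bond and the quaternary C1.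

Step 4
Reactants: 5 ethyl (4R,5S)-5-(2-cyano-2-methylpropyl)-2,2-dimethyl-1,3-dioxolane-4-carboxylate; 6 methylmagnesium bromide
Product: 8 3-[(4S,5R)-5-acetyl-2,2-dimethyl-1,3-dioxolan-4-yl]-2,2-dimethylpropanenitrile, via Weinreb amide 7 (not isolated)
Conditions: MeNH(OMe)·HCl, MeMgBr (excess), THF, −20 to 0 °C; aq. NH4Cl
Reagents that add atoms: none
Why: One-pot Weinreb ketone synthesis: the magnesium amide converts the ester into the N-methoxy-N-methylamide, whose chelated tetrahedral adduct with MeMgBr releases the ketone only on work-up, while the hindered tertiary nitrile is inert to the Grignard reagent at 0 °C.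

Step 5
Reactants: 8 3-[(4S,5R)-5-acetyl-2,2-dimethyl-1,3-dioxolan-4-yl]-2,2-dimethylpropanenitrile
Product: 9 3-[(4S,5S)-5-(1-hydroxyethyl)-2,2-dimethyl-1,3-dioxolan-4-yl]-2,2-dimethylpropanal (both carbinol epimers)
Conditions: DIBAL-H (3 equiv), CH2Cl2, −78 to −20 °C; aq. potassium sodium tartrate, then aq. citric acid (pH 4), 0 °C
Reagents that add atoms: water, O
Why: DIBAL-H reduction of the nitrile to the N-aluminio aldimine (hydrolysed to the neopentyl aldehyde) and of the ketone to the alcohol, which removes the epimerisable α-alkoxy ketone before the basic Wittig step; the uncontrolled carbinol centre is oxidised away in step 7.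

Step 6
Reactants: 9 3-[(4S,5S)-5-(1-hydroxyethyl)-2,2-dimethyl-1,3-dioxolan-4-yl]-2,2-dimethylpropanal; 10 (methoxymethyl)triphenylphosphonium chloride
Product: 11 1-[(4S,5S)-5-(4-methoxy-2,2-dimethylbut-3-en-1-yl)-2,2-dimethyl-1,3-dioxolan-4-yl]ethan-1-ol (E/Z and carbinol mixture)
Conditions: 10 (3 equiv), KOtBu, THF, 0 °C; then 9, 0 °C to rt
Reagents that add atoms: none
Why: Wittig methoxymethylenation (one-carbon homologation) of the non-enolisable α-quaternary aldehyde; the excess ylide tolerates the free hydroxyl as its alkoxide.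

Step 7
Reactants: 11 1-[(4S,5S)-5-(4-methoxy-2,2-dimethylbut-3-en-1-yl)-2,2-dimethyl-1,3-dioxolan-4-yl]ethan-1-ol
Product: 12 1-[(4R,5S)-5-(4-methoxy-2,2-dimethylbut-3-en-1-yl)-2,2-dimethyl-1,3-dioxolan-4-yl]ethan-1-one (E/Z mixture)
Conditions: Dess–Martin periodinane, pyridine, CH2Cl2, 0 °C to rt
Reagents that add atoms: none
Why: Dess–Martin oxidation of the secondary alcohol under pyridine buffering spares the enol ether and the acetonide and should not epimerise C4.

Step 8
Reactants: 12 1-[(4R,5S)-5-(4-methoxy-2,2-dimethylbut-3-en-1-yl)-2,2-dimethyl-1,3-dioxolan-4-yl]ethan-1-one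
Product: 13 4-[(4S,5R)-5-acetyl-2,2-dimethyl-1,3-dioxolan-4-yl]-3,3-dimethylbutanal (the 7-oxo aldehyde)
Conditions: 1 M aq. HCl, THF, 0 °C to rt; used crude
Reagents that add atoms: water, O
Why: Acid-catalysed enol ether hydrolysis (C-protonation, hemiacetal, loss of methanol) is much faster than hydrolysis of the internal dioxolane deactivated by the neighbouring ketone, so the C7 aldehyde is unmasked selectively.

Step 9
Reactants: 13 4-[(4S,5R)-5-acetyl-2,2-dimethyl-1,3-dioxolan-4-yl]-3,3-dimethylbutanal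
Product: 14 (3aS,7aS)-2,2,4,6,6-pentamethyl-3a,6,7,7a-tetrahydro-1,3-benzodioxole-5-carbaldehyde (acetonide of (3S,4S)-3,4-dihydroxy-β-cyclocitral)
Conditions: pyrrolidine (0.3 equiv), AcOH (0.3 equiv), toluene, 20 to 45 °C
Reagents that add atoms: none
Why: Pyrrolidinium acetate condenses selectively with the unhindered aldehyde C7 to give the enamine, whose carbon C6 adds to the C5 ketone; the adduct loses water through its enamine tautomer to the conjugated iminium ion, and hydrolysis releases the enal and the amine. The closest known reaction type is the secondary-amine-salt-catalysed intramolecular aldol condensation of oxo-alkanals to 2-methylcycloalk-1-ene-1-carbaldehydes. The carbocycle C1–C6 is closed in a 6-(enolexo)-exo-trig mode by forming C5–C6, with the C1 gem-dimethyl group compressing the chain (Thorpe–Ingold effect), and it ends trans-fused to the dioxolane. No stereocentre is created, because C5 and C6 become sp2; C3 and C4 are those of L-tartrate. The step needs the aldehyde as donor and the ketone as acceptor and must keep C4: the aldehyde forms its enamine far faster than the hindered α-alkoxy methyl ketone, a ketone-derived enol or enamine at C4 could only give a β-hydroxy aldehyde with a quaternary C4 that cannot eliminate into conjugation and so reverts by retro-aldol, and the 4,5-trans arrangement on the dioxolane is the thermodynamic one, so reversible enolisation under the acetate buffer returns the same configuration.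

Step 10
Reactants: 14 (3aS,7aS)-2,2,4,6,6-pentamethyl-3a,6,7,7a-tetrahydro-1,3-benzodioxole-5-carbaldehyde; 15 dimethyl (1-diazo-2-oxopropyl)phosphonate
Product: 16 (3aS,7aS)-5-ethynyl-2,2,4,6,6-pentamethyl-3a,6,7,7a-tetrahydro-1,3-benzodioxole
Conditions: 15, K2CO3, MeOH, 0 °C to rt
Reagents that add atoms: none
Why: Ohira–Bestmann (Seyferth–Gilbert) homologation: the diazophosphonate anion adds to the aldehyde, cycloelimination and loss of nitrogen give an alkylidene carbene that rearranges to the terminal alkyne, and the fully substituted β-carbon blocks conjugate addition of methoxide.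

Step 11
Reactants: 17 ethyl acetoacetate
Product: 18 ethyl (2E)-3-{[(trifluoromethyl)sulfonyl]oxy}but-2-enoate
Conditions: Tf2O, aq. Me4NOH, hexane, 5 °C
Reagents that add atoms: trifluoromethanesulfonic anhydride, O=S(=O)(OS(=O)(=O)C(F)(F)F)C(F)(F)F
Why: O-Triflation of the β-keto ester enolate; with the non-chelating tetramethylammonium counter-ion the extended enolate reacts, which places the triflate trans to the ester (E), the geometry later found at C9=C10 and C9'=C10'.

Step 12
Reactants: 16 (3aS,7aS)-5-ethynyl-2,2,4,6,6-pentamethyl-3a,6,7,7a-tetrahydro-1,3-benzodioxole; 18 ethyl (2E)-3-{[(trifluoromethyl)sulfonyl]oxy}but-2-enoate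
Product: 19 ethyl (2E)-3-methyl-5-[(3aS,7aS)-2,2,4,6,6-pentamethyl-3a,6,7,7a-tetrahydro-1,3-benzodioxol-5-yl]pent-2-en-4-ynoate
Conditions: PdCl2(PPh3)2 (cat.), CuI (cat.), Et3N, THF, rt
Reagents that add atoms: none
Why: Sonogashira coupling of the terminal alkyne with the activated enol triflate forms C8–C9 with retention of the alkene geometry.

Step 13
Reactants: 19 ethyl (2E)-3-methyl-5-[(3aS,7aS)-2,2,4,6,6-pentamethyl-3a,6,7,7a-tetrahydro-1,3-benzodioxol-5-yl]pent-2-en-4-ynoate
Product: 20 (2E)-3-methyl-5-[(3aS,7aS)-2,2,4,6,6-pentamethyl-3a,6,7,7a-tetrahydro-1,3-benzodioxol-5-yl]pent-2-en-4-yn-1-ol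
Conditions: DIBAL-H (2.2 equiv), CH2Cl2, −78 °C; aq. potassium sodium tartrate
Reagents that add atoms: none
Why: 1,2-Reduction of the conjugated ester by DIBAL-H at −78 °C, where the alkyne, the alkenes and the acetonide are inert.

Step 14
Reactants: 20 (2E)-3-methyl-5-[(3aS,7aS)-2,2,4,6,6-pentamethyl-3a,6,7,7a-tetrahydro-1,3-benzodioxol-5-yl]pent-2-en-4-yn-1-ol
Product: 22 tributyl{(2E)-3-methyl-5-[(3aS,7aS)-2,2,4,6,6-pentamethyl-3a,6,7,7a-tetrahydro-1,3-benzodioxol-5-yl]pent-2-en-4-yn-1-yl}phosphonium bromide, via allylic bromide 21 (not isolated)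
Conditions: CBr4, PPh3, CH2Cl2, −20 °C; then PBu3, 0 °C to rt
Reagents that add atoms: carbon tetrabromide, BrC(Br)(Br)Br; tributylphosphine, CCCCP(CCCC)CCCC
Why: Appel bromination (neutral SN2 at the primary allylic carbon) followed by quaternisation of tributylphosphine; the trialkylphosphonium group is chosen because its allylic ylides olefinate with high E-selectivity.

Step 15
Reactants: 22 tributyl{(2E)-3-methyl-5-[(3aS,7aS)-2,2,4,6,6-pentamethyl-3a,6,7,7a-tetrahydro-1,3-benzodioxol-5-yl]pent-2-en-4-yn-1-yl}phosphonium bromide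
Product: 23 tributyl{(2E)-5-[(3S,4S)-3,4-dihydroxy-2,6,6-trimethylcyclohex-1-en-1-yl]-3-methylpent-2-en-4-yn-1-yl}phosphonium bromide
Conditions: 0.5 M aq. HBr, THF, rt
Reagents that add atoms: none
Why: Acid-catalysed hydrolysis of the strained trans-fused acetonide; ionisation of the allylic C4–O bond is disfavoured here because the unsaturated chain ends in a cationic phosphonium group, so the diol is freed before the acid-labile polyene exists.

Step 16
Reactants: 16 (3aS,7aS)-5-ethynyl-2,2,4,6,6-pentamethyl-3a,6,7,7a-tetrahydro-1,3-benzodioxole; 18 ethyl (2E)-3-{[(trifluoromethyl)sulfonyl]oxy}but-2-enoate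
Product: 25 ethyl (2E,4E)-3-methyl-5-[(3aS,7aS)-2,2,4,6,6-pentamethyl-3a,6,7,7a-tetrahydro-1,3-benzodioxol-5-yl]penta-2,4-dienoate, via alkenyl pinacol boronate 24 (not isolated)
Conditions: HBpin, Cp2Zr(H)Cl (cat.), Et3N (cat.), CH2Cl2, rt; then 18, Pd(PPh3)4 (cat.), aq. K3PO4, THF, 45 °C
Reagents that add atoms: none
Why: Zirconocene-catalysed syn-hydroboration of the terminal alkyne with pinacolborane gives the (E)-alkenylboronate, and its Suzuki–Miyaura coupling with the enol triflate forms C8'–C9' with retention of both alkene geometries.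

Step 17
Reactants: 25 ethyl (2E,4E)-3-methyl-5-[(3aS,7aS)-2,2,4,6,6-pentamethyl-3a,6,7,7a-tetrahydro-1,3-benzodioxol-5-yl]penta-2,4-dienoate
Product: 26 (2E,4E)-3-methyl-5-[(3aS,7aS)-2,2,4,6,6-pentamethyl-3a,6,7,7a-tetrahydro-1,3-benzodioxol-5-yl]penta-2,4-dien-1-ol
Conditions: DIBAL-H (2.2 equiv), CH2Cl2, −78 °C; aq. potassium sodium tartrate
Reagents that add atoms: none
Why: 1,2-Reduction of the dienoate by DIBAL-H at low temperature, as in step 13.

Step 18
Reactants: 26 (2E,4E)-3-methyl-5-[(3aS,7aS)-2,2,4,6,6-pentamethyl-3a,6,7,7a-tetrahydro-1,3-benzodioxol-5-yl]penta-2,4-dien-1-ol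
Product: 28 tributyl{(2E,4E)-3-methyl-5-[(3aS,7aS)-2,2,4,6,6-pentamethyl-3a,6,7,7a-tetrahydro-1,3-benzodioxol-5-yl]penta-2,4-dien-1-yl}phosphonium bromide, via allylic bromide 27 (not isolated)
Conditions: CBr4, PPh3, CH2Cl2, −20 °C; then PBu3, 0 °C to rt
Reagents that add atoms: carbon tetrabromide, BrC(Br)(Br)Br; tributylphosphine, CCCCP(CCCC)CCCC
Why: Appel bromination and phosphine quaternisation under neutral conditions, as in step 14, which avoids acid while the allylic C4–O bond is conjugated to an uncharged diene.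

Step 19
Reactants: 28 tributyl{(2E,4E)-3-methyl-5-[(3aS,7aS)-2,2,4,6,6-pentamethyl-3a,6,7,7a-tetrahydro-1,3-benzodioxol-5-yl]penta-2,4-dien-1-yl}phosphonium bromide
Product: 29 tributyl{(2E,4E)-5-[(3S,4S)-3,4-dihydroxy-2,6,6-trimethylcyclohex-1-en-1-yl]-3-methylpenta-2,4-dien-1-yl}phosphonium bromide
Conditions: 0.5 M aq. HBr, THF, rt
Reagents that add atoms: none
Why: Mild acid hydrolysis of the strained acetonide on the phosphonium salt, as in step 15.

Step 20
Reactants: 23 tributyl{(2E)-5-[(3S,4S)-3,4-dihydroxy-2,6,6-trimethylcyclohex-1-en-1-yl]-3-methylpent-2-en-4-yn-1-yl}phosphonium bromide; 30 (2E,4E,6E)-2,7-dimethylocta-2,4,6-trienedial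
Product: 31 (2E,4E,6E,8E,10E)-13-[(3S,4S)-3,4-dihydroxy-2,6,6-trimethylcyclohex-1-en-1-yl]-2,7,11-trimethyltrideca-2,4,6,8,10-pentaen-12-ynal
Conditions: 30 (3 equiv), NaOMe (MeOH solution), CH2Cl2, 0 °C to rt
Reagents that add atoms: none
Why: Wittig olefination of the allylic tributylphosphonium ylide with one aldehyde group of the excess dialdehyde forms C11=C12, which should be mainly E as is known for allylic trialkylphosphonium ylides; the free hydroxyls are tolerated in methanolic methoxide and the product aldehyde is less electrophilic than 30, which limits double olefination.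

Step 21
Reactants: 31 (2E,4E,6E,8E,10E)-13-[(3S,4S)-3,4-dihydroxy-2,6,6-trimethylcyclohex-1-en-1-yl]-2,7,11-trimethyltrideca-2,4,6,8,10-pentaen-12-ynal; 29 tributyl{(2E,4E)-5-[(3S,4S)-3,4-dihydroxy-2,6,6-trimethylcyclohex-1-en-1-yl]-3-methylpenta-2,4-dien-1-yl}phosphonium bromide
Product: 32 (all-E)-(3S,4S,3'S,4'S)-7,8-didehydro-β,β-carotene-3,4,3',4'-tetrol (target)
Conditions: NaOMe (MeOH solution), CH2Cl2, 0 °C to rt
Reagents that add atoms: none
Why: A second E-selective Wittig olefination of the same type forms C11'=C12' and completes the C40 chain; no protecting group remains, so the acid- and light-sensitive tetrol sees no further reagent.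

**Compound list**

1 | diethyl (4R,5R)-2,2-dimethyl-1,3-dioxolane-4,5-dicarboxylate (diethyl 2,3-O-isopropylidene-L-tartrate) | CCOC(=O)[C@@H]1OC(C)(C)O[C@H]1C(=O)OCC | starting material
2 | ethyl (4R,5S)-5-(hydroxymethyl)-2,2-dimethyl-1,3-dioxolane-4-carboxylate | OC[C@@H]1OC(C)(C)O[C@H]1C(=O)OCC | intermediate
3 | ethyl (4R,5S)-2,2-dimethyl-5-{[(trifluoromethanesulfonyl)oxy]methyl}-1,3-dioxolane-4-carboxylate | FC(F)(F)S(=O)(=O)OC[C@@H]1OC(C)(C)O[C@H]1C(=O)OCC | intermediate
4 | isobutyronitrile | CC(C)C#N | starting material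
5 | ethyl (4R,5S)-5-(2-cyano-2-methylpropyl)-2,2-dimethyl-1,3-dioxolane-4-carboxylate | N#CC(C)(C)C[C@@H]1OC(C)(C)O[C@H]1C(=O)OCC | intermediate
6 | methylmagnesium bromide | C[Mg]Br | starting material
7 | (4R,5S)-5-(2-cyano-2-methylpropyl)-N-methoxy-N,2,2-trimethyl-1,3-dioxolane-4-carboxamide (Weinreb amide, not isolated) | N#CC(C)(C)C[C@@H]1OC(C)(C)O[C@H]1C(=O)N(C)OC | intermediate
8 | 3-[(4S,5R)-5-acetyl-2,2-dimethyl-1,3-dioxolan-4-yl]-2,2-dimethylpropanenitrile | N#CC(C)(C)C[C@@H]1OC(C)(C)O[C@H]1C(C)=O | intermediate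
9 | 3-[(4S,5S)-5-(1-hydroxyethyl)-2,2-dimethyl-1,3-dioxolan-4-yl]-2,2-dimethylpropanal (carbinol epimers) | O=CC(C)(C)C[C@@H]1OC(C)(C)O[C@H]1C(C)O | intermediate
10 | (methoxymethyl)triphenylphosphonium chloride | COC[P+](c1ccccc1)(c1ccccc1)c1ccccc1.[Cl-] | starting material
11 | 1-[(4S,5S)-5-(4-methoxy-2,2-dimethylbut-3-en-1-yl)-2,2-dimethyl-1,3-dioxolan-4-yl]ethan-1-ol (E/Z, carbinol epimers) | COC=CC(C)(C)C[C@@H]1OC(C)(C)O[C@H]1C(C)O | intermediate
12 | 1-[(4R,5S)-5-(4-methoxy-2,2-dimethylbut-3-en-1-yl)-2,2-dimethyl-1,3-dioxolan-4-yl]ethan-1-one (E/Z) | COC=CC(C)(C)C[C@@H]1OC(C)(C)O[C@H]1C(C)=O | intermediate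
13 | 4-[(4S,5R)-5-acetyl-2,2-dimethyl-1,3-dioxolan-4-yl]-3,3-dimethylbutanal | O=CCC(C)(C)C[C@@H]1OC(C)(C)O[C@H]1C(C)=O | intermediate
14 | (3aS,7aS)-2,2,4,6,6-pentamethyl-3a,6,7,7a-tetrahydro-1,3-benzodioxole-5-carbaldehyde | CC1=C(C=O)C(C)(C)C[C@@H]2OC(C)(C)O[C@@H]12 | intermediate
15 | dimethyl (1-diazo-2-oxopropyl)phosphonate | COP(=O)(OC)C(=[N+]=[N-])C(C)=O | starting material
16 | (3aS,7aS)-5-ethynyl-2,2,4,6,6-pentamethyl-3a,6,7,7a-tetrahydro-1,3-benzodioxole | CC1=C(C#C)C(C)(C)C[C@@H]2OC(C)(C)O[C@@H]12 | intermediate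
17 | ethyl acetoacetate | CCOC(=O)CC(C)=O | starting material
18 | ethyl (2E)-3-{[(trifluoromethyl)sulfonyl]oxy}but-2-enoate | CCOC(=O)/C=C(\C)OS(=O)(=O)C(F)(F)F | intermediate
19 | ethyl (2E)-3-methyl-5-[(3aS,7aS)-2,2,4,6,6-pentamethyl-3a,6,7,7a-tetrahydro-1,3-benzodioxol-5-yl]pent-2-en-4-ynoate | CC1=C(C#C/C(C)=C/C(=O)OCC)C(C)(C)C[C@@H]2OC(C)(C)O[C@@H]12 | intermediate
20 | (2E)-3-methyl-5-[(3aS,7aS)-2,2,4,6,6-pentamethyl-3a,6,7,7a-tetrahydro-1,3-benzodioxol-5-yl]pent-2-en-4-yn-1-ol | CC1=C(C#C/C(C)=C/CO)C(C)(C)C[C@@H]2OC(C)(C)O[C@@H]12 | intermediate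
21 | (3aS,7aS)-5-[(3E)-5-bromo-3-methylpent-3-en-1-yn-1-yl]-2,2,4,6,6-pentamethyl-3a,6,7,7a-tetrahydro-1,3-benzodioxole (not isolated) | CC1=C(C#C/C(C)=C/CBr)C(C)(C)C[C@@H]2OC(C)(C)O[C@@H]12 | intermediate
22 | tributyl{(2E)-3-methyl-5-[(3aS,7aS)-2,2,4,6,6-pentamethyl-3a,6,7,7a-tetrahydro-1,3-benzodioxol-5-yl]pent-2-en-4-yn-1-yl}phosphonium bromide | CC1=C(C#C/C(C)=C/C[P+](CCCC)(CCCC)CCCC)C(C)(C)C[C@@H]2OC(C)(C)O[C@@H]12.[Br-] | intermediate
23 | tributyl{(2E)-5-[(3S,4S)-3,4-dihydroxy-2,6,6-trimethylcyclohex-1-en-1-yl]-3-methylpent-2-en-4-yn-1-yl}phosphonium bromide | CC1=C(C#C/C(C)=C/C[P+](CCCC)(CCCC)CCCC)C(C)(C)C[C@H](O)[C@H]1O.[Br-] | intermediate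
24 | 2-{(E)-2-[(3aS,7aS)-2,2,4,6,6-pentamethyl-3a,6,7,7a-tetrahydro-1,3-benzodioxol-5-yl]ethenyl}-4,4,5,5-tetramethyl-1,3,2-dioxaborolane (not isolated) | CC1=C(/C=C/B3OC(C)(C)C(C)(C)O3)C(C)(C)C[C@@H]2OC(C)(C)O[C@@H]12 | intermediate
25 | ethyl (2E,4E)-3-methyl-5-[(3aS,7aS)-2,2,4,6,6-pentamethyl-3a,6,7,7a-tetrahydro-1,3-benzodioxol-5-yl]penta-2,4-dienoate | CC1=C(/C=C/C(C)=C/C(=O)OCC)C(C)(C)C[C@@H]2OC(C)(C)O[C@@H]12 | intermediate
26 | (2E,4E)-3-methyl-5-[(3aS,7aS)-2,2,4,6,6-pentamethyl-3a,6,7,7a-tetrahydro-1,3-benzodioxol-5-yl]penta-2,4-dien-1-ol | CC1=C(/C=C/C(C)=C/CO)C(C)(C)C[C@@H]2OC(C)(C)O[C@@H]12 | intermediate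
27 | (3aS,7aS)-5-[(1E,3E)-5-bromo-3-methylpenta-1,3-dien-1-yl]-2,2,4,6,6-pentamethyl-3a,6,7,7a-tetrahydro-1,3-benzodioxole (not isolated) | CC1=C(/C=C/C(C)=C/CBr)C(C)(C)C[C@@H]2OC(C)(C)O[C@@H]12 | intermediate
28 | tributyl{(2E,4E)-3-methyl-5-[(3aS,7aS)-2,2,4,6,6-pentamethyl-3a,6,7,7a-tetrahydro-1,3-benzodioxol-5-yl]penta-2,4-dien-1-yl}phosphonium bromide | CC1=C(/C=C/C(C)=C/C[P+](CCCC)(CCCC)CCCC)C(C)(C)C[C@@H]2OC(C)(C)O[C@@H]12.[Br-] | intermediate
29 | tributyl{(2E,4E)-5-[(3S,4S)-3,4-dihydroxy-2,6,6-trimethylcyclohex-1-en-1-yl]-3-methylpenta-2,4-dien-1-yl}phosphonium bromide | CC1=C(/C=C/C(C)=C/C[P+](CCCC)(CCCC)CCCC)C(C)(C)C[C@H](O)[C@H]1O.[Br-] | intermediate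
30 | (2E,4E,6E)-2,7-dimethylocta-2,4,6-trienedial | O=C/C(C)=C/C=C/C=C(C)/C=O | starting material
31 | (2E,4E,6E,8E,10E)-13-[(3S,4S)-3,4-dihydroxy-2,6,6-trimethylcyclohex-1-en-1-yl]-2,7,11-trimethyltrideca-2,4,6,8,10-pentaen-12-ynal | CC1=C(C#C/C(C)=C/C=C/C(C)=C/C=C/C=C(C)/C=O)C(C)(C)C[C@H](O)[C@H]1O | intermediate
32 | (all-E)-(3S,4S,3'S,4'S)-7,8-didehydro-β,β-carotene-3,4,3',4'-tetrol | CC1=C(C#C/C(C)=C/C=C/C(C)=C/C=C/C=C(C)/C=C/C=C(C)/C=C/C2=C(C)[C@H](O)[C@@H](O)CC2(C)C)C(C)(C)C[C@H](O)[C@H]1O | target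

**Step count and risks**

Total step count: 21. Longest linear sequence: 16 (steps 1–10, 12–15, 20, 21).

Steps most likely to fail:

1. Step 9 (ring closure). The closure onto the ketone may be slowed by the strain of the developing trans-fused dioxolane. Epimerisation or β-elimination at C4 through the ketone enamine, or further reaction of the enal through its dienamine, could then overtake it. Fallback: set out from enol ether 12 and bypass 13. BF3·OEt2 in CH2Cl2 at −78 °C activates the ketone and the enol ether carbon C6 attacks it (Lewis-acid aldol addition of Mukaiyama/Prins type; the donor regiochemistry is fixed by the enol ether and no amine or base is present). Aqueous NaHCO3 work-up hydrolyses the oxocarbenium ion to the β-hydroxy aldehyde (3aR,7aS)-4-hydroxy-2,2,4,6,6-pentamethylhexahydro-1,3-benzodioxole-5-carbaldehyde F1, as a mixture at the two new centres. Martin sulfurane in CH2Cl2 at rt then dehydrates the tertiary alcohol towards the acidic C6–H and gives 14, where the route is rejoined.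

2. Step 3 (alkylation beside an ester). The lithiated nitrile may add to the ester carbonyl or deprotonate C4 next to it, with opening of the dioxolane or loss of configuration, instead of displacing the triflate. Fallback: set out from 1 and remove the carbonyl before the alkylation. LiAlH4 (THF, 0 °C) gives the diol 2,3-O-isopropylidene-L-threitol F2; NaH then TBSCl (THF) gives the mono-silyl ether F3; Tf2O and pyridine give the triflate F4; lithiated 4 (LDA, THF, −78 °C) gives the nitrile F5; DIBAL-H gives the aldehyde F6; the ylide from 10 gives the enol ether F7; Bu4NF gives the primary alcohol F8; Swern oxidation gives the aldehyde F9; MeMgBr (THF, −78 °C) gives 11, where the route is rejoined. Steps 4 and 5 fall away.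

3. Step 16 (one-pot hydroboration and coupling). Hydroboration of the hindered enyne may be incomplete, or protodeboronation and slow transmetalation may erode the coupling. Fallback: set out from 14 and form C7'=C8' by Horner–Wadsworth–Emmons olefination with the lithium anion of triethyl 3-methyl-4-phosphonobut-2-enoate (LiHMDS, THF–DMPU, −78 to 0 °C). This gives 25 directly after chromatographic removal of the 2Z isomer, makes no new compound, and rejoins the route at 25.

Further compounds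
F1 | step 9 | (3aR,7aS)-4-hydroxy-2,2,4,6,6-pentamethylhexahydro-1,3-benzodioxole-5-carbaldehyde (epimers at the two new centres) | CC1(O)C(C=O)C(C)(C)C[C@@H]2OC(C)(C)O[C@@H]12
F2 | step 3 | [(4S,5S)-2,2-dimethyl-1,3-dioxolane-4,5-diyl]dimethanol | OC[C@@H]1OC(C)(C)O[C@H]1CO
F3 | step 3 | [(4S,5S)-5-({[tert-butyl(dimethyl)silyl]oxy}methyl)-2,2-dimethyl-1,3-dioxolan-4-yl]methanol | OC[C@@H]1OC(C)(C)O[C@H]1CO[Si](C)(C)C(C)(C)C
F4 | step 3 | [(4S,5S)-5-({[tert-butyl(dimethyl)silyl]oxy}methyl)-2,2-dimethyl-1,3-dioxolan-4-yl]methyl trifluoromethanesulfonate | FC(F)(F)S(=O)(=O)OC[C@@H]1OC(C)(C)O[C@H]1CO[Si](C)(C)C(C)(C)C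
F5 | step 3 | 3-[(4S,5S)-5-({[tert-butyl(dimethyl)silyl]oxy}methyl)-2,2-dimethyl-1,3-dioxolan-4-yl]-2,2-dimethylpropanenitrile | N#CC(C)(C)C[C@@H]1OC(C)(C)O[C@H]1CO[Si](C)(C)C(C)(C)C
F6 | step 3 | 3-[(4S,5S)-5-({[tert-butyl(dimethyl)silyl]oxy}methyl)-2,2-dimethyl-1,3-dioxolan-4-yl]-2,2-dimethylpropanal | O=CC(C)(C)C[C@@H]1OC(C)(C)O[C@H]1CO[Si](C)(C)C(C)(C)C
F7 | step 3 | tert-butyl{[(4S,5S)-5-(4-methoxy-2,2-dimethylbut-3-en-1-yl)-2,2-dimethyl-1,3-dioxolan-4-yl]methoxy}dimethylsilane (E/Z) | COC=CC(C)(C)C[C@@H]1OC(C)(C)O[C@H]1CO[Si](C)(C)C(C)(C)C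
F8 | step 3 | [(4S,5S)-5-(4-methoxy-2,2-dimethylbut-3-en-1-yl)-2,2-dimethyl-1,3-dioxolan-4-yl]methanol (E/Z) | COC=CC(C)(C)C[C@@H]1OC(C)(C)O[C@H]1CO
F9 | step 3 | (4R,5S)-5-(4-methoxy-2,2-dimethylbut-3-en-1-yl)-2,2-dimethyl-1,3-dioxolane-4-carbaldehyde (E/Z) | COC=CC(C)(C)C[C@@H]1OC(C)(C)O[C@H]1C=O
F0 | step 16 | none | none
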